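The earlier runs and the new flask are simulated for an exercise; scatter was added.

At early times the west run is quick, with 0.050 M of product at 3.1 min, yet at 87 min it holds 0.178 M and 0.222 M of substrate is still unturned.

| setting | west | north-east | east | south-east |
|---|---|---|---|---|
| substrate | 0.400 M | 0.400 M | 0.600 M | 0.400 M |
| free catalyst | 0.00800 M | 0.0240 M | 0.00800 M | 0.00800 M |
| time |  |  |  | 520 min |

| run | time / min | [product] / M |
|---|---|---|
| west run | 3.1 | 0.050 |
| west run | 9.5 | 0.079 |
| west run | 18 | 0.117 |
| west run | 29 | 0.140 |
| west run | 41 | 0.152 |
| west run | 55 | 0.165 |
| west run | 70 | 0.168 |
| west run | 87 | 0.178 |
| north-east run | 3.1 | 0.086 |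
| north-east run | 9.5 | 0.130 |
| north-east run | 18 | 0.161 |
| north-east run | 29 | 0.175 |
| north-east run | 41 | 0.191 |
| north-east run | 55 | 0.202 |
| north-east run | 70 | 0.211 |
| north-east run | 87 | 0.210 |
| east run | 3.1 | 0.066 |
| east run | 9.5 | 0.131 |
| east run | 18 | 0.171 |
| east run | 29 | 0.207 |
| east run | 41 | 0.225 |
| east run | 55 | 0.240 |
| east run | 70 | 0.260 |
| east run | 87 | 0.265 |

(readings scatter by 0.004 M)

1. reaction order in [free catalyst] at the outset, round the charge of the west run, defined at two percent of the substrate turned into product
2. reaction order in [substrate] at the outset, round the charge of the west run, defined at two percent of the substrate turned into product (one fixed amount of product, the same in the runs compared)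
3. product in the south-east run at 520 min, as a share of the substrate charged
4. which of these the readings show (the catalyst dies in pairs / an uncatalysed path runs beside / the product kills the catalyst / the product binds the substrate / nothing beyond the main steps)

- Overall: substrate -> product, with free catalyst as catalyst.
- Constant volume, constant temperature.
- What is held in complexes is read along with the free species.
- An order is taken over about fifteen percent of the charge, up and down.

A first reading is a plain pseudo-first-order reaction in substrate. The east run supports that part: at 87 min it has turned 44.2 % of its charge, the west run 44.5 %. So the measure of work done is y, the logarithm of substrate charged over substrate left. But y flattens in the west run, so the catalyst there is fading.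

Product might be the killer. The test is whether equal catalyst charge times time gives equal product, as a loss second order in catalyst does. The north-east run at 29 min and the west run at 87 min, equal in catalyst charge times time, hold 0.175 M and 0.178 M of product, a gap smaller than the scatter of 0.004 M. That scaling fits a loss second order in catalyst. Free catalyst then falls as one over one plus t/τ, and y equals a times the logarithm of one plus t/τ. Here τ, the catalyst half-life, is the time in which the charge first halves, and it shrinks as the charge grows.

Ignoring the one, y at the west reading of 9.5 min is 0.220 and y at the north-east reading of 87 min is 0.744. Over that span of charge times time, a comes to 0.158. With the west y of 0.589 at 87 min, τ comes to 2.16 min. The objection is that the west reading at 9.5 min has t/τ of just 4.40, so the one cannot be dropped. Keeping it gives a = 0.168 and, for the west charge, τ = 2.71 min.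

Now the half-lives can be counted. Each halving of the catalyst adds the same 0.117 to y. By 520 min the south-east run, charged like the west run, is reckoned to have passed 7.59 halvings, so my estimate is 58.7 % of its substrate turned.

The forecast gives 58 %, lower than my estimate, between 55 % and 61 %, with order 1 in catalyst, 1.14 in substrate, and the verdict that the catalyst dies in pairs. Against a product poison it argues: “Product-driven death would scale the plateau far more with catalyst”.

    free catalyst + substrate ⇌ catalyst-substrate complex (20.52 M⁻¹ min⁻¹, 199.8 min⁻¹)
    catalyst-substrate complex → product + free catalyst (111.0 min⁻¹)
    2 free catalyst → 2 spent catalyst (21.48 M⁻¹ min⁻¹)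

The south-east run gives 59.2 %. Round the west charge the orders are 1.0 in free catalyst and 1.1 in substrate, and the readings show that the catalyst dies in pairs. Without that loss the same run reaches 100 % instead of 59.2 %, so the loss of free catalyst in pairs is the main reason for the substrate left over. At the reckoned 0.117 per halving, the south-east result stands for 7.66 halvings. For the north-east run τ reckons to 0.904 min, which puts half of its substrate turned at 55.1 min. That run reaches this point at 53.0 min.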